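Numbering (germacrane): C1 ketone, C4–C5 oxirane, C6 lactone CH–O, C7=C11 butenolide alkene, C8 CH–OAc, C10 C(CH3)OAc, C12 lactone C=O, C13 CH2OH, C14/C15 the methyls on C10/C4. Ring A is the ten-membered carbocycle, ring B the oxirane, ring C the butenolide.
Enabling feature: the tetrasubstituted C7=C11 alkene lies inside five-membered ring C (O–C6–C7=C11–C12). It can therefore be cut to a C7 ketone and a phosphonate carbon C11 that is already tied to C6 through the C6–O–C12 ester, which places carbanion and carbonyl in a 1,5 relationship.
Cuts in retrosynthetic order: C13 O–PMB, C7=C11 (ring C), C6–O acyl bond, C2–S, C4/C5–O (ring B), C2–C3 (ring A), C1–C2, C5–C6, C7–C8.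
Forward: citramalic acid (C1, C8–C10, C14) is extended at C8 by an allyl unit (C7, C6), at C6 by a methallyl unit (C3–C5, C15) and at C1 by a sulfonylmethyl unit (C2). Ring A closes first (C2–C3, vinyl epoxide with zerovalent palladium), ring B second, ring C last.
Stereochemistry: C10 comes from (R)-citramalic acid. C8 and C6 come from two allylborations controlled by the same (+)-Ipc2BOMe. C7 is a temporary centre that reinforces the C6 addition and is erased on oxidation. C4 and C5 come from C6–OH-directed, peripheral epoxidation of the E alkene.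

Key step: step 20

Remark on the chemistry: C2 in 17 and 18 and C11 in 25–29 are carried as epimer mixtures because both centres are erased later. C5 in 12–16 is a temporary centre that is lost in the π-allyl complex.

Step 1
Reactants: 1 (R)-citramalic acid
Product: 2 2-[(4R)-2,2,4-trimethyl-5-oxo-1,3-dioxolan-4-yl]acetic acid
Conditions: Me2C(OMe)2, TsOH·H2O (cat.), CH2Cl2, rt
Reagents that add atoms: 2,2-dimethoxypropane COC(C)(C)OC
Why: Acid-catalysed acetal exchange (dioxolanone formation) ties the C10 hydroxyl and the C1 carboxyl into the favoured five-membered ring, leaves the C8 carboxyl free and does not touch the C10 stereocentre, which comes from the chiral pool.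

Step 2
Reactants: 2 2-[(4R)-2,2,4-trimethyl-5-oxo-1,3-dioxolan-4-yl]acetic acid
Product: 3 (5R)-5-(2-hydroxyethyl)-2,2,5-trimethyl-1,3-dioxolan-4-one
Conditions: BH3·SMe2, THF, 0 °C to rt; aqueous work-up
Reagents that add atoms: none
Why: Chemoselective borane reduction of a free carboxylic acid (through the acyloxyborane) is much faster than attack on the lactone-type C1 carbonyl, so only C8 should be reduced; 3 is carried on at once to avoid translactonisation.

Step 3
Reactants: 3 (5R)-5-(2-hydroxyethyl)-2,2,5-trimethyl-1,3-dioxolan-4-one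
Product: 4 2-[(4R)-2,2,4-trimethyl-5-oxo-1,3-dioxolan-4-yl]acetaldehyde (C8 aldehyde)
Conditions: Dess–Martin periodinane, CH2Cl2, 0 °C to rt
Reagents that add atoms: none
Why: Dess–Martin oxidation of the primary alcohol runs under neutral conditions that should leave the acid- and base-labile dioxolanone intact and cannot over-oxidise.

Step 4
Reactants: 4 C8 aldehyde; 5 allyl(diisopropylamino)dimethylsilane
Product: 8 (3R,5S)-3-hydroxy-5-[(1R)-1-hydroxyprop-2-enyl]-3-methyloxolan-2-one, via borinate adduct 6 (not isolated), via dioxolanone diol 7 (not isolated)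
Conditions: 5, n-BuLi, TMEDA, Et2O, 0 °C; (+)-Ipc2BOMe, −78 °C; BF3·OEt2; 4, −78 °C; then KF, KHCO3, 30% H2O2, THF–MeOH, rt; PPTS (cat.), CH2Cl2, rt
Reagents that add atoms: hydrogen peroxide OO
Why: Reagent-controlled γ-silylallylboration through a chair-like Zimmerman–Traxler transition state, in which the E-configured allylborane gives the anti C7/C8 relationship and the isopinocampheyl groups derived from (−)-α-pinene direct C7 to the Re face of the aldehyde (8S), is followed by Tamao–Fleming oxidation of C7–Si with retention and by lactonisation of the new C8 hydroxyl onto C1 with loss of acetone, so that one ring masks both C8–O and C1.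

Step 5
Reactants: 8 lactone diol
Product: 9 (3R,5S)-3-hydroxy-3-methyl-5-[(1R)-1-(triethylsilyloxy)prop-2-enyl]oxolan-2-one
Conditions: TESCl, imidazole, CH2Cl2, 0 °C
Reagents that add atoms: chlorotriethylsilane CC[Si](Cl)(CC)CC
Why: Silylation with a chlorosilane and imidazole is governed by steric access, so the secondary allylic C7 hydroxyl should react and the tertiary C10 hydroxyl should not.

Step 6
Reactants: 9 C7 triethylsilyl ether
Product: 10 (2S)-2-[(2S,4R)-4-hydroxy-4-methyl-5-oxooxolan-2-yl]-2-(triethylsilyloxy)acetaldehyde (C6 aldehyde)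
Conditions: O3, CH2Cl2, −78 °C; PPh3
Reagents that add atoms: ozone [O-][O+]=O
Why: Ozonolysis with reductive work-up cleaves the only alkene to the C6 aldehyde under neutral conditions, which matters because this β-acyloxy aldehyde would eliminate with base; 10 is used without storage.

Step 7
Reactants: 10 C6 aldehyde; 11 3-chloro-2-methylprop-1-ene (methallyl chloride)
Product: 12 syn C5-chloro C6-hydroxy adduct (C3=C4 isopropenyl, C7 OTES, lactone unchanged; C6–O anti to C7–O, C7–O anti to C8–O)
Conditions: 11, (+)-Ipc2BOMe, LiN(c-C6H11)2, Et2O, −95 °C; BF3·OEt2; 10, −95 °C; aq. NaOAc, H2O2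
Reagents that add atoms: none
Why: γ-Chloroallylboration (allylboration through a chair transition state) with the Z-configured borane made in the flask gives the syn chlorohydrin, the isopinocampheyl groups again directing attack to the Re face of the aldehyde to set C6 in the 1,2-anti sense that α-oxygenated aldehydes prefer on their own (Felkin–Anh/Cornforth, matched case), while C5 is only a temporary centre.

Step 8
Reactants: 12 chlorohydrin
Product: 13 cis C5–C6 vinyl epoxide lactone (C4 isopropenyl, C7 OTES, free C10–OH)
Conditions: DBU, CH2Cl2, rt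
Reagents that add atoms: none
Why: Intramolecular Williamson-type SN2 displacement of the allylic chloride by the C6 oxygen inverts C5 and gives the cis vinyl epoxide without breaking the C6–O bond, and the amidine base should harm neither lactone nor silyl ether.

Step 9
Reactants: 13 vinyl epoxide lactone; 14 methyl phenyl sulfone
Product: 15 open-chain β-keto sulfone diol (C1 ketone, C2 CH2SO2Ph, free C8–OH and C10–OH)
Conditions: 14 (3.5 equiv), n-BuLi, THF, −78 to 0 °C; 13, −78 to −40 °C; AcOH quench at −40 °C
Reagents that add atoms: none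
Why: Claisen-type acylation of the sulfonyl carbanion by the lactone forms C1–C2 and frees C8–OH and C10–OH in one operation, the product being held as its unreactive enolate so that a second addition is excluded, and the low temperature with an acid quench should hold back attack on the epoxide and 1,2-silyl migration from C7 to C8.

Step 10
Reactants: 15 β-keto sulfone diol
Product: 16 C8,C10-bis-acetate of 15 (cyclisation substrate)
Conditions: Ac2O, pyridine, DMAP (cat.), CH2Cl2, 0 °C to rt
Reagents that add atoms: acetic anhydride CC(=O)OC(C)=O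
Why: DMAP-catalysed acetylation (nucleophilic catalysis) esterifies the secondary C8 and the tertiary C10 hydroxyl, the fast reaction at C8 draining the open-chain form from its equilibrium with the C1 hemiketal, and pyridine is too weak a base to enolise the β-keto sulfone appreciably.

Step 11
Reactants: 16 cyclisation substrate
Product: 17 ring A allylic alcohol ((4E)-cyclodecenone with C2 SO2Ph, C6 OH, C7 OTES, C8 OAc, C10 OAc)
Conditions: Pd(PPh3)4 (10 mol %), dppe (20 mol %), THF, reflux, slow addition at high dilution
Reagents that add atoms: none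
Why: Tsuji–Trost-type macrocyclisation under neutral conditions, in which zerovalent palladium ionises the allylic C5–O bond, the released C6 alkoxide deprotonates the β-keto sulfone and the soft carbanion C2 attacks the unhindered π-allyl terminus C3, should close ring A with the E C4=C5 alkene (syn π-allyl isomer), leave the C6–O bond and its configuration untouched and give C2 as an inconsequential epimer mixture.

Step 12
Reactants: 17 ring A allylic alcohol
Product: 18 4R,5R epoxide of 17 (rings A and B)
Conditions: mCPBA, CH2Cl2–pH 7 phosphate buffer, 0 °C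
Reagents that add atoms: 3-chloroperbenzoic acid OOC(=O)c1cccc(Cl)c1
Why: Henbest-type hydroxyl-directed epoxidation, because in the conformer that avoids A(1,3) strain between C15 and the C6 substituents C6–H lies in the alkene plane, C7 points into the ring and C6–OH sits on the outer face, so that hydrogen-bonded delivery and peripheral attack both place the oxygen on the face that gives the 4R,5R oxirane.

Step 13
Reactants: 18 epoxy sulfone
Product: 19 desulfonylated epoxy alcohol (C2 CH2, free C6–OH)
Conditions: Bu3SnH, AIBN (cat.), toluene, 90 °C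
Reagents that add atoms: none
Why: Radical desulfonylation of an α-sulfonyl ketone with tin hydride (stannyl radical at the carbonyl oxygen, β-scission of C2–S, protonation of the tin enolate) should spare the C10 acetate next to the same ketone, which electron-transfer reductants would cleave, and it removes the C2 stereocentre at a stage where no alkene is left to isomerise.

Step 14
Reactants: 20 triethyl phosphonoacetate; 21 formaldehyde (used as paraformaldehyde)
Product: 23 ethyl 2-(diethoxyphosphoryl)acrylate, via hydroxymethyl adduct 22 (not isolated)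
Conditions: (CH2O)n, piperidine (cat.), MeOH, reflux; then TsOH·H2O (cat.), toluene, Dean–Stark reflux
Reagents that add atoms: none
Why: Knoevenagel-type hydroxymethylation of the active methylene with formaldehyde followed by acid-catalysed dehydration is the standard entry to 2-phosphonoacrylates and introduces C13.

Step 15
Reactants: 23 ethyl 2-(diethoxyphosphoryl)acrylate; 24 4-methoxybenzyl alcohol
Product: 25 ethyl 2-(diethoxyphosphoryl)-3-(4-methoxybenzyloxy)propanoate
Conditions: NaH (0.1 equiv), THF, 0 °C
Reagents that add atoms: none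
Why: Base-catalysed oxa-Michael addition of the benzylic alkoxide to the doubly activated alkene places the protected oxygen on C13 and creates C11 as a racemic centre, which is of no consequence.

Step 16
Reactants: 25 phosphono ester
Product: 26 2-(diethoxyphosphoryl)-3-(4-methoxybenzyloxy)propanoic acid
Conditions: LiOH·H2O (1.1 equiv), THF–H2O, 0 °C; 1 M HCl to pH 3
Reagents that add atoms: lithium hydroxide [Li+].[OH-]
Why: Saponification distinguishes the carboxylic ester from the less electrophilic phosphonate esters, and the low temperature with about one equivalent of hydroxide should keep retro-Michael loss of the benzylic alkoxide small.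

Step 17
Reactants: 19 epoxy alcohol; 26 phosphono acid
Product: 27 C6 2-(diethoxyphosphoryl)-3-(4-methoxybenzyloxy)propanoate of 19
Conditions: DCC, DMAP (cat.), CH2Cl2, 0 °C to rt
Reagents that add atoms: none
Why: Steglich esterification, which for phosphonoacetic acids can run through a phosphonoketene and therefore tolerates hindered alcohols, acylates the only free hydroxyl (C6) without touching any stereocentre.

Step 18
Reactants: 27 C6 phosphono ester
Product: 28 C7 alcohol
Conditions: HF·pyridine, pyridine, THF, 0 °C
Reagents that add atoms: none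
Why: Fluoride-mediated cleavage of the triethylsilyl ether under buffered, weakly acidic conditions should spare epoxide, acetates, PMB ether and phosphonate and keep acyl migration to C7–OH slow; 28 is oxidised at once.

Step 19
Reactants: 28 C7 alcohol
Product: 29 ten-membered C7 ketone carrying the phosphono ester on C6–O (olefination precursor)
Conditions: Dess–Martin periodinane, pyridine, CH2Cl2, 0 °C to rt
Reagents that add atoms: none
Why: Dess–Martin oxidation converts the C7 carbinol into the ketone under neutral buffered conditions, erases the temporary C7 centre and should not epimerise C6 or C8.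

Step 20
Reactants: 29 olefination precursor
Product: 31 C13 4-methoxybenzyl ether of the target, via β-hydroxyphosphonate lactone 30 (not isolated)
Conditions: LiCl, i-Pr2NEt, MeCN, 0 °C to rt
Reagents that add atoms: none
Why: The lithium-complexed phosphono ester is deprotonated at C11 by the tertiary amine, the carbanion adds to the C7 carbonyl to give the β-oxido phosphonate 30, its oxygen attacks phosphorus, and the oxaphosphetane collapses by syn elimination of diethyl phosphate to leave C7=C11. The closest known reaction is the intramolecular Horner–Wadsworth–Emmons reaction of α-(phosphonoacyloxy) ketones under Masamune–Roush conditions, an established butenolide synthesis. Ring C (O–C6–C7–C11–C12) closes by 5-exo-trig attack on C7=O; the closure is formally enolendo, but much of the charge rests on the exocyclic phosphoryl group, which relaxes the orbital constraint. No new stereocentre remains, because C7 and C11 of 30 both become sp2, so the C11 epimers of 29 converge and the alkene geometry is fixed by the ring. The step needs attack at C7 and not at C1, no removal of C6–H or C8–H (epimerisation, or β-elimination that opens the oxirane) and no expulsion of the benzylic alkoxide from the C11 carbanion. These are secured by the five-membered transition state against a nine-membered bridged one, by the activation of C7 through two α-oxygen substituents while C1 is shielded by quaternary C10, by the phosphono ester C–H being the most acidic site once lithium is bound so that a weak amine suffices, and by ring closure being faster than the reversible loss of alkoxide.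

Step 21
Reactants: 31 PMB ether
Product: 32 CNP0266633.2 (target)
Conditions: DDQ, CH2Cl2–pH 7 buffer, 0 °C
Reagents that add atoms: none
Why: Oxidative cleavage of the electron-rich benzyl ether with DDQ (hydride abstraction, then hydrolysis of the oxocarbenium ion) proceeds at neutral pH, so the epoxide, both acetates and the base-sensitive butenolide should survive.

Compound list
1 | (R)-citramalic acid, (2R)-2-hydroxy-2-methylbutanedioic acid | OC(=O)C[C@@](C)(O)C(=O)O | starting material
2 | 2-[(4R)-2,2,4-trimethyl-5-oxo-1,3-dioxolan-4-yl]acetic acid | OC(=O)C[C@@]1(C)OC(C)(C)OC1=O | intermediate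
3 | (5R)-5-(2-hydroxyethyl)-2,2,5-trimethyl-1,3-dioxolan-4-one | OCC[C@@]1(C)OC(C)(C)OC1=O | intermediate
4 | 2-[(4R)-2,2,4-trimethyl-5-oxo-1,3-dioxolan-4-yl]acetaldehyde | O=CC[C@@]1(C)OC(C)(C)OC1=O | intermediate
5 | allyl(diisopropylamino)dimethylsilane | C=CC[Si](C)(C)N(C(C)C)C(C)C | starting material
6 | borinate adduct: C8 O-diisopinocampheylborinate of the anti C7-silyl C8-carbinol | C=C[C@@H]([Si](C)(C)N(C(C)C)C(C)C)[C@@H](OB([C@H]1C[C@H]2C[C@@H]([C@@H]1C)C2(C)C)[C@H]1C[C@H]2C[C@@H]([C@@H]1C)C2(C)C)C[C@@]1(C)OC(C)(C)OC1=O | intermediate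
7 | dioxolanone diol, (5R)-5-[(2S,3R)-2,3-dihydroxypent-4-enyl]-2,2,5-trimethyl-1,3-dioxolan-4-one | C=C[C@@H](O)[C@@H](O)C[C@@]1(C)OC(C)(C)OC1=O | intermediate
8 | (3R,5S)-3-hydroxy-5-[(1R)-1-hydroxyprop-2-enyl]-3-methyloxolan-2-one | C=C[C@@H](O)[C@@H]1C[C@@](C)(O)C(=O)O1 | intermediate
9 | (3R,5S)-3-hydroxy-3-methyl-5-[(1R)-1-(triethylsilyloxy)prop-2-enyl]oxolan-2-one | C=C[C@@H](O[Si](CC)(CC)CC)[C@@H]1C[C@@](C)(O)C(=O)O1 | intermediate
10 | (2S)-2-[(2S,4R)-4-hydroxy-4-methyl-5-oxooxolan-2-yl]-2-(triethylsilyloxy)acetaldehyde | O=C[C@@H](O[Si](CC)(CC)CC)[C@@H]1C[C@@](C)(O)C(=O)O1 | intermediate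
11 | 3-chloro-2-methylprop-1-ene | C=C(C)CCl | starting material
12 | syn chlorohydrin, (3R,5S)-5-[(1R,2S,3S)-3-chloro-2-hydroxy-4-methyl-1-(triethylsilyloxy)pent-4-enyl]-3-hydroxy-3-methyloxolan-2-one | C=C(C)[C@H](Cl)[C@@H](O)[C@@H](O[Si](CC)(CC)CC)[C@@H]1C[C@@](C)(O)C(=O)O1 | intermediate
13 | cis C5–C6 vinyl epoxide lactone (isopropenyl on C5, C7 OTES, C8–O/C1 γ-lactone, C10 OH) | C=C(C)[C@H]1O[C@H]1[C@@H](O[Si](CC)(CC)CC)[C@@H]1C[C@@](C)(O)C(=O)O1 | intermediate
14 | methyl phenyl sulfone | CS(=O)(=O)c1ccccc1 | starting material
15 | open-chain β-keto sulfone diol (C1 ketone, C2 CH2SO2Ph, C8 OH, C10 OH, C7 OTES, cis vinyl epoxide) | C=C(C)[C@H]1O[C@H]1[C@@H](O[Si](CC)(CC)CC)[C@@H](O)C[C@@](C)(O)C(=O)CS(=O)(=O)c1ccccc1 | intermediate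
16 | C8,C10-bis-acetate of 15 | C=C(C)[C@H]1O[C@H]1[C@@H](O[Si](CC)(CC)CC)[C@@H](OC(C)=O)C[C@@](C)(OC(C)=O)C(=O)CS(=O)(=O)c1ccccc1 | intermediate
17 | ring A allylic alcohol, (4E)-cyclodecenone with C2 SO2Ph (epimers), C6 OH, C7 OTES, C8 OAc, C10 OAc | CC(=O)O[C@H]1C[C@@](C)(OC(C)=O)C(=O)C(S(=O)(=O)c2ccccc2)C/C(C)=C/[C@@H](O)[C@H]1O[Si](CC)(CC)CC | intermediate
18 | 4R,5R epoxide of 17 | CC(=O)O[C@H]1C[C@@](C)(OC(C)=O)C(=O)C(S(=O)(=O)c2ccccc2)C[C@@]2(C)O[C@@H]2[C@@H](O)[C@H]1O[Si](CC)(CC)CC | intermediate
19 | desulfonylated epoxy alcohol (free C6–OH, C7 OTES) | CC(=O)O[C@H]1C[C@@](C)(OC(C)=O)C(=O)CC[C@@]2(C)O[C@@H]2[C@@H](O)[C@H]1O[Si](CC)(CC)CC | intermediate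
20 | triethyl phosphonoacetate | CCOC(=O)CP(=O)(OCC)OCC | starting material
21 | formaldehyde (as paraformaldehyde) | C=O | starting material
22 | ethyl 2-(diethoxyphosphoryl)-3-hydroxypropanoate | CCOC(=O)C(CO)P(=O)(OCC)OCC | intermediate
23 | ethyl 2-(diethoxyphosphoryl)acrylate | CCOC(=O)C(=C)P(=O)(OCC)OCC | intermediate
24 | 4-methoxybenzyl alcohol | COc1ccc(CO)cc1 | starting material
25 | ethyl 2-(diethoxyphosphoryl)-3-(4-methoxybenzyloxy)propanoate (racemic) | CCOC(=O)C(COCc1ccc(OC)cc1)P(=O)(OCC)OCC | intermediate
26 | 2-(diethoxyphosphoryl)-3-(4-methoxybenzyloxy)propanoic acid (racemic) | OC(=O)C(COCc1ccc(OC)cc1)P(=O)(OCC)OCC | intermediate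
27 | C6 phosphono ester of 19 (C11 epimers, C7 OTES) | CC(=O)O[C@H]1C[C@@](C)(OC(C)=O)C(=O)CC[C@@]2(C)O[C@@H]2[C@@H](OC(=O)C(COCc2ccc(OC)cc2)P(=O)(OCC)OCC)[C@H]1O[Si](CC)(CC)CC | intermediate
28 | C7 alcohol from 27 | CC(=O)O[C@H]1C[C@@](C)(OC(C)=O)C(=O)CC[C@@]2(C)O[C@@H]2[C@@H](OC(=O)C(COCc2ccc(OC)cc2)P(=O)(OCC)OCC)[C@H]1O | intermediate
29 | ten-membered C7 ketone with the phosphono ester on C6–O (C11 epimers) | CC(=O)O[C@H]1C[C@@](C)(OC(C)=O)C(=O)CC[C@@]2(C)O[C@@H]2[C@@H](OC(=O)C(COCc2ccc(OC)cc2)P(=O)(OCC)OCC)C1=O | intermediate
30 | β-hydroxyphosphonate lactone (C7 OH, C11 phosphonate, ring C closed; C7 and C11 undefined) | CC(=O)O[C@H]1C[C@@](C)(OC(C)=O)C(=O)CC[C@@]2(C)O[C@@H]2[C@H]2OC(=O)C(COCc3ccc(OC)cc3)(P(=O)(OCC)OCC)C12O | intermediate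
31 | C13 4-methoxybenzyl ether of the target | CC(=O)O[C@H]1C[C@@](C)(OC(C)=O)C(=O)CC[C@@]2(C)O[C@@H]2[C@H]2OC(=O)C(COCc3ccc(OC)cc3)=C12 | intermediate
32 | CNP0266633.2 (4R,5R,6S,8S,10R) | CC(=O)O[C@H]1C[C@@](C)(OC(C)=O)C(=O)CC[C@@]2(C)O[C@@H]2[C@H]2OC(=O)C(CO)=C12 | target

Total step count: 21. Longest linear sequence: 18 (steps 1–13 and 17–21). Steps 14–16 form the three-step side branch to acid 26.

Steps most likely to fail

Step 11 (closure of ring A). Ring closure may be outrun by several processes:
- oligomerisation;
- attack at C5, which closes an eight-membered ring;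
- closure through the anti π-allyl isomer, which gives the Z alkene;
- β-hydride loss from the π-allyl complex.

The fallback fixes the electrophilic carbon and the alkene geometry before the ring is closed and uses no palladium. It sets out from 16. SN2′ opening of the vinyl epoxide with MgBr2·OEt2 (Et2O, −40 °C), with bromide entering at C3 and equilibration to the more substituted E alkene, should give the (E)-C3 allylic bromide with free C6–OH F1. Slow addition of F1 to Cs2CO3 in MeCN at high dilution should then alkylate the β-keto sulfone carbon C2 by direct SN2 displacement. This comes back to the route at 17.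

Step 20 (key olefination). The C11 carbanion may expel the benzylic alkoxide from C13 faster than it adds to the hindered C7 carbonyl. Alternatively, the base may remove C6–H, which triggers epimerisation or opening of the oxirane. The fallback keeps the same disconnection but makes the conjugate addition part of the closure (known tandem oxa-Michael/Horner–Wadsworth–Emmons chemistry of 2-phosphonoacrylates). It sets out from 19.
- Acrylate 23 is saponified (LiOH, THF–H2O) to 2-(diethoxyphosphoryl)acrylic acid F2.
- Coupling of F2 with 19 (DCC, DMAP) gives the C6 2-phosphonoacrylate F3.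
- HF·pyridine gives the C7 alcohol F4.
- Dess–Martin periodinane gives the C7 ketone F5.
- The lithium alkoxide of 24 (from 24 and LiN(SiMe3)2, THF, −20 °C) then adds to C13 of F5. The C11 carbanion generated in this way closes onto C7, so that any loss of alkoxide only regenerates the acceptor.

This comes back to the route at 31.

Step 10 (bis-acetylation). Three processes may compete with acetylation of the tertiary C10 hydroxyl: hemiketalisation of C8–OH onto the activated C1 ketone, elimination of the hemiketal towards a sulfonyl enol ether, and O-acetylation of the acidic β-keto sulfone. The fallback introduces C2 at the sulfide oxidation level, where the methylene is not acidic and the ketone is less electrophilic. It sets out from 13. Addition of PhSCH2Li (thioanisole, n-BuLi, DABCO, THF) to the lactone gives the α-phenylthio ketone diol F6. Ac2O, pyridine and DMAP give its bis-acetate F7. Oxidation at sulfur with mCPBA (2 equiv, CH2Cl2–pH 7 buffer, −20 °C), which is faster than epoxidation of the deactivated 1,1-disubstituted alkene, comes back to the route at 16.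

Further compounds
F1 | step 11 | (E)-C3 allylic bromide with free C6–OH (C7 OTES, C8 and C10 OAc, β-keto sulfone) | BrC/C(C)=C/[C@@H](O)[C@@H](O[Si](CC)(CC)CC)[C@@H](OC(C)=O)C[C@@](C)(OC(C)=O)C(=O)CS(=O)(=O)c1ccccc1
F2 | step 20 | 2-(diethoxyphosphoryl)acrylic acid | C=C(C(=O)O)P(=O)(OCC)OCC
F3 | step 20 | C6 2-(diethoxyphosphoryl)acrylate of 19 | CC(=O)O[C@H]1C[C@@](C)(OC(C)=O)C(=O)CC[C@@]2(C)O[C@@H]2[C@@H](OC(=O)C(=C)P(=O)(OCC)OCC)[C@H]1O[Si](CC)(CC)CC
F4 | step 20 | C7 alcohol from F3 | CC(=O)O[C@H]1C[C@@](C)(OC(C)=O)C(=O)CC[C@@]2(C)O[C@@H]2[C@@H](OC(=O)C(=C)P(=O)(OCC)OCC)[C@H]1O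
F5 | step 20 | C7 ketone with the 2-phosphonoacrylate on C6–O | CC(=O)O[C@H]1C[C@@](C)(OC(C)=O)C(=O)CC[C@@]2(C)O[C@@H]2[C@@H](OC(=O)C(=C)P(=O)(OCC)OCC)C1=O
F6 | step 10 | α-phenylthio ketone diol | C=C(C)[C@H]1O[C@H]1[C@@H](O[Si](CC)(CC)CC)[C@@H](O)C[C@@](C)(O)C(=O)CSc1ccccc1
F7 | step 10 | bis-acetate of F6 | C=C(C)[C@H]1O[C@H]1[C@@H](O[Si](CC)(CC)CC)[C@@H](OC(C)=O)C[C@@](C)(OC(C)=O)C(=O)CSc1ccccc1
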